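**Retrosynthetic overview**

1. The route rests on C4, C3 and the formyl carbon of ring B (numbering: ring B = C1(aryl)–C2(CH2OH)–C3(CHO)=C4–C4a–C8a; ring A = C4a, C5, C6, C7(OH), C8(OMe), C8a). These three carbons are a buta-1,3-diene unit that can be inserted between C4a (as an aryl bromide, para to the C7 oxygen) and C2 (as a malonate carbanion).
2. Target 24 ⇐ protected enal 22 (two deprotections) ⇐ saturated aldehyde 21 (C3=C4 by dehydrogenation) ⇐ vinyl tetralin 18 (alkene cleavage removes the fourth diene carbon) ⇐ trans monoester 15 ⇐ 2,2-diester 13.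
3. Key disconnection: 13 ⇒ bromoaryl malonate 11 + buta-1,3-diene 12, forming C4–C4a and C2–C3 and closing ring B in a Pd-catalysed [4+2] carboannulation.
4. 11 ⇒ arylidene malonate 9 + arylboronic acid 10 (C1–aryl bond; Rh/chiral diene 1,4-addition sets C1); 9 ⇒ bromoaldehyde 7 + dimethyl malonate 8; 7 from 2,3-dihydroxybenzaldehyde 1.
5. Ring order: ring A and the dimethoxyphenyl ring are bought; ring B is the only ring formed (step 6); C2 is set afterwards by equilibration trans to the C1 aryl group.

Key step: step 6

Assumption: one enantiomer of 2,5-diphenylbicyclo[2.2.2]octa-2,5-diene is taken to deliver the aryl group to the face of 9 that gives (S)-11; which one does so is not asserted.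
Remark: all names use the numbering of the overview; compounds 13 to 21 are carried as mixtures of C3 epimers, which converge when C3 becomes trigonal in step 11.

**Route**

Step 1
Reactants: 1 2,3-dihydroxybenzaldehyde; 2 benzyl bromide
Product: 3 3-(benzyloxy)-2-hydroxybenzaldehyde
Conditions: NaH (2.2 equiv), DMSO, 20 °C; then 2 (1.0 equiv); aq. HCl work-up
Reagents that add atoms: benzyl bromide, BrCc1ccccc1
Why: Double deprotonation gives a dianion whose 3-phenoxide, neither chelated by nor conjugated to the formyl group, is the more nucleophilic oxygen, so one equivalent of benzyl bromide should alkylate O3 selectively (Williamson etherification).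

Step 2
Reactants: 3 3-(benzyloxy)-2-hydroxybenzaldehyde; 4 iodomethane
Product: 5 3-(benzyloxy)-2-methoxybenzaldehyde
Conditions: K2CO3, DMF, 25 °C
Reagents that add atoms: iodomethane, CI
Why: Williamson methylation of the remaining formyl-chelated phenol should go to completion with excess iodomethane under carbonate conditions.

Step 3
Reactants: 5 3-(benzyloxy)-2-methoxybenzaldehyde; 6 N-bromosuccinimide
Product: 7 3-(benzyloxy)-6-bromo-2-methoxybenzaldehyde
Conditions: DMF, 25 °C, dark
Reagents that add atoms: N-bromosuccinimide, O=C1CCC(=O)N1Br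
Why: Electrophilic aromatic bromination should go para to the benzyloxy oxygen (C6), because the flanked 2-methoxy group is twisted out of conjugation and activates C5 less, the outcome known for 2,3-dimethoxybenzaldehyde under these conditions.

Step 4
Reactants: 7 3-(benzyloxy)-6-bromo-2-methoxybenzaldehyde; 8 dimethyl malonate
Product: 9 dimethyl 2-{[3-(benzyloxy)-6-bromo-2-methoxyphenyl]methylidene}propanedioate
Conditions: piperidine (0.2 equiv), AcOH (0.2 equiv), toluene, reflux, Dean–Stark
Reagents that add atoms: dimethyl malonate, COC(=O)CC(=O)OC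
Why: Knoevenagel condensation driven by azeotropic removal of water; the symmetric malonate makes the alkene geometry irrelevant.

Step 5
Reactants: 9 dimethyl 2-{[3-(benzyloxy)-6-bromo-2-methoxyphenyl]methylidene}propanedioate; 10 (3,4-dimethoxyphenyl)boronic acid
Product: 11 dimethyl 2-{(S)-[3-(benzyloxy)-6-bromo-2-methoxyphenyl](3,4-dimethoxyphenyl)methyl}propanedioate
Conditions: [RhCl(C2H4)2]2 (2.5 mol%), the appropriate enantiomer of 2,5-diphenylbicyclo[2.2.2]octa-2,5-diene (5.5 mol%), KOH (0.5 equiv), 10 (2 equiv), 1,4-dioxane/H2O 10:1, 50 °C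
Reagents that add atoms: (3,4-dimethoxyphenyl)boronic acid, COc1ccc(B(O)O)cc1OC
Why: Rh-catalysed asymmetric 1,4-addition (Hayashi–Miyaura reaction): the aryl–rhodium(diene) species formed by transmetalation inserts the electron-poor alkene with the chiral diene choosing the face at C1, protonation of the rhodium malonate enolate releases (S)-11, and the aryl bromide is inert to monovalent rhodium at 50 °C.

Step 6
Reactants: 11 dimethyl 2-{(S)-[3-(benzyloxy)-6-bromo-2-methoxyphenyl](3,4-dimethoxyphenyl)methyl}propanedioate; 12 buta-1,3-diene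
Product: 13 dimethyl (1S)-7-(benzyloxy)-1-(3,4-dimethoxyphenyl)-3-ethenyl-8-methoxy-3,4-dihydro-1H-naphthalene-2,2-dicarboxylate (both C3 epimers)
Conditions: Pd(OAc)2 (5 mol%), [HP(t-Bu)3]BF4 (10 mol%), K2CO3 (2.5 equiv), 12 (5 equiv, 2 M in THF), DMF, 90 °C, sealed tube
Reagents that add atoms: buta-1,3-diene, C=CC=C
Why: Pd(OAc)2 is reduced in the flask to zerovalent palladium carrying P(t-Bu)3, which inserts into the electron-rich C4a–Br bond; the aryl–palladium bromide then adds across one double bond of 12 with the aryl group on the terminal carbon (new C4–C4a bond), giving an η3-allyl complex of divalent palladium that spans C3, the future formyl carbon and the terminal CH2. The carbonate-generated malonate anion at C2 attacks this allyl unit at its near terminus C3 on the face opposite the metal (new C2–C3 bond) and releases zerovalent palladium. The closest known reaction type is the Larock carboannulation of 1,3-dienes by ortho-halobenzyl malonates, which gives 3-vinyltetralin-2,2-dicarboxylates. Ring B closes in a 6-exo mode at the allyl carbon nearer the arene, the alternative being attack at the far CH2 to give an eight-membered ring. The new stereocentre C3 is set relative to C1 by a chair-like transition state (C1 aryl pseudoaxial because of the peri C8 methoxy group, vinyl pseudoequatorial), but its configuration is immaterial because C3 later becomes trigonal, and C1 carries no acidic hydrogen and is untouched. The step needs diene insertion to outrun C–H arylation of the neighbouring dimethoxyphenyl ring and butadiene telomerisation, which the excess of 12, the bulky electron-rich phosphine and the moderate temperature should secure, while aryl delivery to the diene terminus is intrinsic to forming the stabilised allyl complex.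

Step 7
Reactants: 13 dimethyl (1S)-7-(benzyloxy)-1-(3,4-dimethoxyphenyl)-3-ethenyl-8-methoxy-3,4-dihydro-1H-naphthalene-2,2-dicarboxylate (both C3 epimers)
Product: 15 methyl (1S,2S)-7-(benzyloxy)-1-(3,4-dimethoxyphenyl)-3-ethenyl-8-methoxy-1,2,3,4-tetrahydronaphthalene-2-carboxylate (1,2-trans; C3 epimers), via C2-epimeric monoester mixture 14 (not isolated)
Conditions: LiCl (3 equiv), H2O (2 equiv), DMSO, 150 °C; aqueous work-up; then NaOMe (0.5 equiv), MeOH/THF, 50 °C
Reagents that add atoms: none
Why: Krapcho dealkoxycarbonylation (chloride SN2 at a methyl ester, loss of CO2, protonation) removes one ester, and methoxide then equilibrates the only enolisable centre, C2, toward the ester anti to the C1 aryl group, which peri strain with the C8 methoxy group holds pseudoaxial; the minor cis ester is separable and can be resubmitted to NaOMe.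

Step 8
Reactants: 15 methyl (1S,2S)-7-(benzyloxy)-1-(3,4-dimethoxyphenyl)-3-ethenyl-8-methoxy-1,2,3,4-tetrahydronaphthalene-2-carboxylate
Product: 16 [(1S,2S)-7-(benzyloxy)-1-(3,4-dimethoxyphenyl)-3-ethenyl-8-methoxy-1,2,3,4-tetrahydronaphthalen-2-yl]methanol
Conditions: LiAlH4, THF, 0 °C
Reagents that add atoms: none
Why: Hydride reduction of the ester to the primary alcohol; aryl ethers and the vinyl group are inert, and C2 is no longer epimerisable once it carries CH2OH.

Step 9
Reactants: 16 [(1S,2S)-7-(benzyloxy)-1-(3,4-dimethoxyphenyl)-3-ethenyl-8-methoxy-1,2,3,4-tetrahydronaphthalen-2-yl]methanol; 17 tert-butyldimethylsilyl chloride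
Product: 18 tert-butyl{[(1S,2S)-7-(benzyloxy)-1-(3,4-dimethoxyphenyl)-3-ethenyl-8-methoxy-1,2,3,4-tetrahydronaphthalen-2-yl]methoxy}dimethylsilane
Conditions: imidazole, DMF, 25 °C
Reagents that add atoms: tert-butyldimethylsilyl chloride, CC(C)(C)[Si](C)(C)Cl
Why: Silylation of the only free hydroxyl, so that the aldehyde made next cannot close a five-membered lactol onto it.

Step 10
Reactants: 18 tert-butyl{[(1S,2S)-7-(benzyloxy)-1-(3,4-dimethoxyphenyl)-3-ethenyl-8-methoxy-1,2,3,4-tetrahydronaphthalen-2-yl]methoxy}dimethylsilane; 19 ozone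
Product: 21 (1S,2R)-7-(benzyloxy)-2-{[tert-butyl(dimethyl)silyl]oxymethyl}-1-(3,4-dimethoxyphenyl)-8-methoxy-1,2,3,4-tetrahydronaphthalene-3-carbaldehyde (C3 epimers), via secondary ozonide 20 (not isolated)
Conditions: O3, CH2Cl2, −78 °C, Sudan Red 7B end point; then PPh3, −78 °C to 25 °C
Reagents that add atoms: ozone, [O-][O+]=O
Why: Ozonolysis with reductive work-up: the monosubstituted alkene should react far faster than the alkoxyarenes, the indicator dye marks the end point, and PPh3 reduces the ozonide to the aldehyde and formaldehyde, which excises the fourth butadiene carbon.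

Step 11
Reactants: 21 (1S,2R)-7-(benzyloxy)-2-{[tert-butyl(dimethyl)silyl]oxymethyl}-1-(3,4-dimethoxyphenyl)-8-methoxy-1,2,3,4-tetrahydronaphthalene-3-carbaldehyde
Product: 22 (1S,2R)-7-(benzyloxy)-2-{[tert-butyl(dimethyl)silyl]oxymethyl}-1-(3,4-dimethoxyphenyl)-8-methoxy-1,2-dihydronaphthalene-3-carbaldehyde
Conditions: IBX (2 equiv), 4-methoxypyridine N-oxide (2 equiv), DMSO, 25 °C
Reagents that add atoms: none
Why: IBX dehydrogenation of an aldehyde through its enol: hydrogen should be lost from benzylic C4 (two weaker, less hindered C–H bonds and a styrene-conjugated product) and not from the tertiary C2, and the room-temperature N-oxide variant spares C1, C2 and the electron-rich rings.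

Step 12
Reactants: 22 (1S,2R)-7-(benzyloxy)-2-{[tert-butyl(dimethyl)silyl]oxymethyl}-1-(3,4-dimethoxyphenyl)-8-methoxy-1,2-dihydronaphthalene-3-carbaldehyde
Product: 23 (1S,2R)-2-{[tert-butyl(dimethyl)silyl]oxymethyl}-1-(3,4-dimethoxyphenyl)-7-hydroxy-8-methoxy-1,2-dihydronaphthalene-3-carbaldehyde
Conditions: BCl3 (2.5 equiv), pentamethylbenzene (3 equiv), CH2Cl2, −78 °C; aq. NaHCO3
Reagents that add atoms: none
Why: Lewis acid debenzylation in which BCl3 activates the aryl benzyl ether and pentamethylbenzene traps the benzyl cation (Friedel–Crafts), which at −78 °C should spare the aryl methyl ethers, the enal, the styrenic alkene and largely the primary silyl ether; any silyl loss only anticipates step 13.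

Step 13
Reactants: 23 (1S,2R)-2-{[tert-butyl(dimethyl)silyl]oxymethyl}-1-(3,4-dimethoxyphenyl)-7-hydroxy-8-methoxy-1,2-dihydronaphthalene-3-carbaldehyde
Product: 24 vitekwangin B, (1S,2R)-1-(3,4-dimethoxyphenyl)-7-hydroxy-2-(hydroxymethyl)-8-methoxy-1,2-dihydronaphthalene-3-carbaldehyde
Conditions: HF·pyridine, pyridine, THF, 0 °C to 25 °C
Reagents that add atoms: none
Why: Fluoride-mediated desilylation under buffered, non-basic conditions, so that the free phenol is never turned into a phenoxide conjugated to the enal; C1 and C2 are not touched.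

**Compound list**

1 | 2,3-dihydroxybenzaldehyde | O=Cc1cccc(O)c1O | starting material
2 | benzyl bromide | BrCc1ccccc1 | starting material
3 | 3-(benzyloxy)-2-hydroxybenzaldehyde | O=Cc1cccc(OCc2ccccc2)c1O | intermediate
4 | iodomethane | CI | starting material
5 | 3-(benzyloxy)-2-methoxybenzaldehyde | O=Cc1cccc(OCc2ccccc2)c1OC | intermediate
6 | N-bromosuccinimide | O=C1CCC(=O)N1Br | starting material
7 | 3-(benzyloxy)-6-bromo-2-methoxybenzaldehyde | O=Cc1c(Br)ccc(OCc2ccccc2)c1OC | intermediate
8 | dimethyl malonate | COC(=O)CC(=O)OC | starting material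
9 | dimethyl 2-{[3-(benzyloxy)-6-bromo-2-methoxyphenyl]methylidene}propanedioate | COC(=O)C(C(=O)OC)=Cc1c(Br)ccc(OCc2ccccc2)c1OC | intermediate
10 | (3,4-dimethoxyphenyl)boronic acid | COc1ccc(B(O)O)cc1OC | starting material
11 | dimethyl 2-{(S)-[3-(benzyloxy)-6-bromo-2-methoxyphenyl](3,4-dimethoxyphenyl)methyl}propanedioate | COC(=O)C(C(=O)OC)[C@@H](c1ccc(OC)c(OC)c1)c1c(Br)ccc(OCc2ccccc2)c1OC | intermediate
12 | buta-1,3-diene | C=CC=C | starting material
13 | dimethyl (1S)-7-(benzyloxy)-1-(3,4-dimethoxyphenyl)-3-ethenyl-8-methoxy-3,4-dihydro-1H-naphthalene-2,2-dicarboxylate, both C3 epimers | COc1ccc([C@H]2c3c(ccc(OCc4ccccc4)c3OC)CC(C=C)C2(C(=O)OC)C(=O)OC)cc1OC | intermediate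
14 | methyl (1S)-7-(benzyloxy)-1-(3,4-dimethoxyphenyl)-3-ethenyl-8-methoxy-1,2,3,4-tetrahydronaphthalene-2-carboxylate, mixture at C2 and C3 | COc1ccc([C@H]2c3c(ccc(OCc4ccccc4)c3OC)CC(C=C)C2C(=O)OC)cc1OC | intermediate
15 | methyl (1S,2S)-7-(benzyloxy)-1-(3,4-dimethoxyphenyl)-3-ethenyl-8-methoxy-1,2,3,4-tetrahydronaphthalene-2-carboxylate, 1,2-trans, C3 epimers | COc1ccc([C@H]2c3c(ccc(OCc4ccccc4)c3OC)CC(C=C)[C@@H]2C(=O)OC)cc1OC | intermediate
16 | [(1S,2S)-7-(benzyloxy)-1-(3,4-dimethoxyphenyl)-3-ethenyl-8-methoxy-1,2,3,4-tetrahydronaphthalen-2-yl]methanol, C3 epimers | COc1ccc([C@H]2c3c(ccc(OCc4ccccc4)c3OC)CC(C=C)[C@@H]2CO)cc1OC | intermediate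
17 | tert-butyldimethylsilyl chloride | CC(C)(C)[Si](C)(C)Cl | starting material
18 | tert-butyldimethylsilyl ether of 16 | COc1ccc([C@H]2c3c(ccc(OCc4ccccc4)c3OC)CC(C=C)[C@@H]2CO[Si](C)(C)C(C)(C)C)cc1OC | intermediate
19 | ozone | [O-][O+]=O | starting material
20 | secondary ozonide of 18 (C3 carries a 1,2,4-trioxolan-3-yl group) | COc1ccc([C@H]2c3c(ccc(OCc4ccccc4)c3OC)CC(C3OCOO3)[C@@H]2CO[Si](C)(C)C(C)(C)C)cc1OC | intermediate
21 | (1S,2R)-7-(benzyloxy)-2-{[tert-butyl(dimethyl)silyl]oxymethyl}-1-(3,4-dimethoxyphenyl)-8-methoxy-1,2,3,4-tetrahydronaphthalene-3-carbaldehyde, C3 epimers | COc1ccc([C@H]2c3c(ccc(OCc4ccccc4)c3OC)CC(C=O)[C@@H]2CO[Si](C)(C)C(C)(C)C)cc1OC | intermediate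
22 | (1S,2R)-7-(benzyloxy)-2-{[tert-butyl(dimethyl)silyl]oxymethyl}-1-(3,4-dimethoxyphenyl)-8-methoxy-1,2-dihydronaphthalene-3-carbaldehyde | COc1ccc([C@H]2c3c(ccc(OCc4ccccc4)c3OC)C=C(C=O)[C@@H]2CO[Si](C)(C)C(C)(C)C)cc1OC | intermediate
23 | (1S,2R)-2-{[tert-butyl(dimethyl)silyl]oxymethyl}-1-(3,4-dimethoxyphenyl)-7-hydroxy-8-methoxy-1,2-dihydronaphthalene-3-carbaldehyde | COc1ccc([C@H]2c3c(ccc(O)c3OC)C=C(C=O)[C@@H]2CO[Si](C)(C)C(C)(C)C)cc1OC | intermediate
24 | vitekwangin B, (1S,2R)-1-(3,4-dimethoxyphenyl)-7-hydroxy-2-(hydroxymethyl)-8-methoxy-1,2-dihydronaphthalene-3-carbaldehyde | COc1ccc([C@H]2c3c(ccc(O)c3OC)C=C(C=O)[C@@H]2CO)cc1OC | target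

**Step count**

Total: 13 steps. Longest linear sequence: 13 steps (1 to 24).

**Steps most likely to fail**

Step 6 (key step). Three processes may compete with diene insertion and ring closure: the aryl–palladium intermediate may arylate a C–H bond of the neighbouring dimethoxyphenyl ring (fluorene formation); zerovalent palladium may telomerise butadiene with the malonate C–H before oxidative addition; or the hindered tertiary malonate may attack the allyl complex so slowly that β-hydride elimination to an aryl diene takes over. The fallback separates the two bond formations and sets out from 11. Stille coupling with allyltributylstannane (Pd(PPh3)4, toluene, 100 °C) should give the allylarene dimethyl 2-{(S)-[3-(benzyloxy)-2-methoxy-6-(prop-2-enyl)phenyl](3,4-dimethoxyphenyl)methyl}propanedioate F1, which already holds the C4–C4a bond. Cross-metathesis with (Z)-but-2-ene-1,4-diyl diacetate (second-generation Grubbs catalyst, CH2Cl2, 40 °C) should give the allylic acetate dimethyl 2-{(S)-[6-((E)-4-acetoxybut-2-enyl)-3-(benzyloxy)-2-methoxyphenyl](3,4-dimethoxyphenyl)methyl}propanedioate F2. Intramolecular Tsuji–Trost alkylation (Pd(PPh3)4, NaH, THF, 65 °C) then passes through the same allyl complex, forms C2–C3 in the 6-exo mode and comes back to the route at 13.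

Step 5. The doubly ortho-substituted aryl group at the β-carbon is twisted and shields the alkene, so insertion may be slow enough for protodeboronation of 10 to win, or the ligand may discriminate the two faces poorly. The fallback gives up catalytic induction and sets out from 9. Copper-catalysed conjugate addition of commercial (3,4-dimethoxyphenyl)magnesium bromide (CuBr·SMe2 10 mol%, THF, −20 °C) should give racemic dimethyl 2-{[3-(benzyloxy)-6-bromo-2-methoxyphenyl](3,4-dimethoxyphenyl)methyl}propanedioate F3. Preparative chromatography on a chiral stationary phase then separates the enantiomers, and the (S) enantiomer comes back to the route at 11.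

Step 11. The hypervalent iodine oxidant may go beyond the enal (oxidation at the doubly benzylic C1–H or of the electron-rich rings), or hydrogen may be lost toward C2 instead of C4. The fallback replaces the iodine oxidant by a palladium-mediated dehydrogenation and sets out from 21. Enol silylation (TMSOTf, Et3N, CH2Cl2, 0 °C) should give the trimethylsilyl enol ether of 21, with a (trimethylsilyloxy)methylidene group at C3, F4. Saegusa–Ito oxidation (Pd(OAc)2 1.1 equiv, MeCN, 25 °C) should then give the enal by β-hydride elimination of a benzylic C4 hydrogen from the palladium enolate, coming back to the route at 22.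

**Further compounds**

F1 | step 6 | dimethyl 2-{(S)-[3-(benzyloxy)-2-methoxy-6-(prop-2-enyl)phenyl](3,4-dimethoxyphenyl)methyl}propanedioate | COC(=O)C(C(=O)OC)[C@@H](c1ccc(OC)c(OC)c1)c1c(CC=C)ccc(OCc2ccccc2)c1OC
F2 | step 6 | dimethyl 2-{(S)-[6-((E)-4-acetoxybut-2-enyl)-3-(benzyloxy)-2-methoxyphenyl](3,4-dimethoxyphenyl)methyl}propanedioate | COC(=O)C(C(=O)OC)[C@@H](c1ccc(OC)c(OC)c1)c1c(C/C=C/COC(C)=O)ccc(OCc2ccccc2)c1OC
F3 | step 5 | racemic dimethyl 2-{[3-(benzyloxy)-6-bromo-2-methoxyphenyl](3,4-dimethoxyphenyl)methyl}propanedioate | COC(=O)C(C(=O)OC)C(c1ccc(OC)c(OC)c1)c1c(Br)ccc(OCc2ccccc2)c1OC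
F4 | step 11 | trimethylsilyl enol ether of 21, (1S,2R), (trimethylsilyloxy)methylidene group at C3 | COc1ccc([C@H]2c3c(ccc(OCc4ccccc4)c3OC)CC(=CO[Si](C)(C)C)[C@@H]2CO[Si](C)(C)C(C)(C)C)cc1OC
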